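## The problem

Target 26 is a 1,7-diarylheptanoid. Its chain runs from C1 (bearing the 4-hydroxy-3-methoxyphenyl ring) to C7 (bearing the 4-hydroxyphenyl ring) and is folded into a single oxane by an ether bridge between C1 and C5. The ring atoms are O, C1, C2, C3, C4 and C5; C3 carries a hydroxyl and C5 carries the CH(OH)CH2Ar arm (C6, C7). There are four stereocentres (1S,3R,5S,6R). The aryl group at C1 and the side arm at C5 are trans across the ring oxygen, which is the less stable arrangement, so acid equilibration, oxa-Michael closure or oxocarbenium reduction would all drift to the cis isomer. C5 and C6 are vicinal (erythro) and are best taken together from one fragment. The C3 hydroxyl is anti to the C5 oxygen and can be set from C5 by 1,3-induction. C1 is 1,5 to C5 and out of reach of acyclic induction, so it has to enter enantiopure and be fixed in a stereospecific step. The C1–O bond is a benzylic ether para to a phenolic oxygen and will ionise under acid or cleave under forcing hydrogenolysis; the β-oxygenated ketone intermediates of any carbonyl route eliminate easily; both phenols need protection. The enabling feature is the 1,3,5-oxygen pattern: C3 lies between two methylenes (C2, C4), each attached to an oxygen-bearing carbon (C1, C5). C3 can therefore be an acyl dianion equivalent that links two terminal epoxides, C1–C2 and C4–C5.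

## Retrosynthesis

**Protecting groups (26 ⇒ 25 ⇒ 24).** The last cuts are the aryl O–S bond and two O–benzyl bonds. The guaiacol oxygen is carried as a tosylate and not as a third benzyl ether, because the electron-poor sulfonyloxyarene protects C1 against ionisation throughout. Hydrogenolysis is placed before sulfonate removal so that the benzylic C1–O ring bond is reduced while the ring is still electron-poor. The forward steps must leave C1 untouched.

**Ring closure (24 ⇒ 23 ⇒ 22).** The O–C1 bond is cut. The alternatives are to cut O–C5 (substitution next to the C6 oxygen) or a ring C–C bond (Prins or oxa-Michael logic, which gives 2,6-cis). Cutting O–C1 lets the trans ring arise by SN2 displacement at an activated benzylic carbon with inversion. The precursor is the open-chain mesylate 23, which has no ring and has C1 in the configuration opposite to the target. The forward step needs clean inversion without ionisation.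

**Differentiating O1 (22 ⇒ 21 ⇒ 20 ⇒ 19).** Mesylate 22 comes from alcohol 21, which comes from silyl ether 20, the acetonide of anti diol 19. The acetonide masks O3 and O5 together so that O1 alone can be unmasked and activated. The demand is orthogonality: fluoride for silicon, mild acid for the acetal.

**C3 stereocentre (19 ⇒ 18).** The C3–H bond is cut back to ketone 18. A hydroxyl-directed reduction from the free C5 hydroxyl gives the 3,5-anti diol, so no chiral reagent is needed for C3. The forward reaction needs a free C5 hydroxyl and a blocked O1.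

**Key disconnection (18 ⇒ 17 ⇒ 13 + 4 + 10).** The ketone is unmasked from dithiane 17, and 17 is cut at C2–C3 and C3–C4 into silyl dithiane 13, aryl oxirane 4 and epoxy ether 10. Aldol cuts at the same bonds would create C1 or C5 in the coupling and need two separate stereocontrol events. The epoxide cut brings C1, C5 and C6 in ready-made and leaves O1 silylated and O5 free, exactly as the reduction needs. The chain is reduced to three small pieces with at most two stereocentres each. The forward reaction (via 14, 15 and 16) needs terminal opening of both epoxides and a silyl shift that occurs only on command.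

**Aryl oxirane (4 ⇒ 3 ⇒ 2 ⇒ 1).** Oxirane 4 is the slow-reacting enantiomer of racemate 3 in a hydrolytic kinetic resolution. Racemate 3 is the methylene-transfer product of O-tosylvanillin 2, made from vanillin 1. This is shorter than dihydroxylation of a styrene followed by closure.

**Epoxy ether (10 ⇒ 9 ⇒ 8 ⇒ 5 + 6).** Benzyl ether 10 comes from erythro epoxy alcohol 9, the product of a Sharpless kinetic resolution of racemic allylic alcohol 8. Alcohol 8 comes from acrolein 6 and the Grignard reagent 7 of benzylic chloride 5. One catalytic step fixes C5 and C6 together.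

**Linchpin (13 ⇒ 11).** Silyl dithiane 13 comes from 1,3-dithiane 11 by lithiation (12) and silylation.

## Roads not taken

**Alternative 1:** The cut is the C1=C2 bond of a cyclic enol ether, with C1 entering as an ester carbonyl. Acylation of the C5 hydroxyl of a C3-vinyl carbinol segment gives aroyl ester A1. Methylenation with Cp2Ti(CH2)(Cl)AlMe2 and ring-closing metathesis with second-generation Grubbs catalyst give 6-aryl dihydropyran A2.
- Merits: the fragment union is an esterification, the most dependable coupling of all four plans. No carbanion meets a sulfonate, and both phenols can be benzyl ethers.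
- Weak points: A2 has no stereocentre at C1. Hydrogen must be added across the enol ether, and both catalytic hydrogenation and protonation followed by hydride delivery place the aryl group equatorial and cis to the C5 arm. That is the epimer not wanted here. The titanium reagent is needed in stoichiometric amount, and metathesis onto an aryl-substituted enol ether is slow.
- Comparison: this road is more robust than the chosen one up to the ring and about equal in length. It ends at the wrong C1 configuration with no stereospecific way to correct it. The chosen plan sets C1 by SN2 inversion from a resolved epoxide.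

**Alternative 2:** The cuts are C3–C4 and O–C5. Aldoxime A3 (C1 to C3) is oxidised with NaOCl in the presence of allylic benzyl ether A4, and a nitrile oxide cycloaddition gives isoxazoline A5. Reductive N–O cleavage and hydrolysis would give ketone 18 of the present route.
- Merits: no strongly basic organometallic is used, so the aryl sulfonate is safe. A4 needs no epoxidation. The end game is identical to the chosen one.
- Weak points: C5 is created in the cycloaddition under substrate control by the C6 benzyloxy group (inside-alkoxy preference). For acyclic allyl ethers this is usually only moderate, so a C5 epimer has to be removed. Self-condensation of the oxidised oxime competes, and A3 needs its own asymmetric entry to C1.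
- Comparison: in functional-group tolerance this road is as good as or better than the chosen plan, and the step count is similar. The chosen plan sets against it that C5 arrives already fixed, together with C6, in one enantiopure epoxide.

**Alternative 3:** The cut is O–C5 with inversion. The trans-5,6-epoxy alcohol A6 has its free C1 hydroxyl already in the target configuration. Under catalytic camphorsulfonic acid it closes in a 6-exo mode to oxane A7 and releases the C6 hydroxyl.
- Merits: C5 and C6 come from alkene geometry and one reagent-controlled epoxidation. Ring closure and unveiling of the C6 hydroxyl are one step. No leaving group is needed at the benzylic carbon, so the acetonide, fluoride and mesylate operations of the chosen plan disappear and one hydrogenolysis finishes the synthesis.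
- Weak points: acid is applied to a C1 carbinol, and then to a C1 ether, that is benzylic to an electron-rich benzyloxy-methoxy ring. Ionisation there would erode C1 or equilibrate to the cis ring. C1, C3 and the epoxide have to be installed one after another on a linear chain.
- Comparison: on paper this is the shortest end game and in that respect better than the chosen plan. The chosen plan sets against it its convergence (three small pieces joined in one flask) and the fact that no acid meets an electron-rich benzylic C–O bond, because the ring stays electron-poor until closure is complete.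

Key step: step 8

Remark on the chemistry: chain compounds carry the heptanoid locants C1 (guaiacyl carbon) to C7. The CIP letter at C3 changes with the group on O1 (S in 19, 20, 22, 23; R in 21 and 24 to 26), although the spatial arrangement is the same throughout.

## Route

Step 1
Reactants: 1 vanillin
Product: 2 4-formyl-2-methoxyphenyl 4-methylbenzenesulfonate
Conditions: TsCl, Et3N, DMAP (cat.), CH2Cl2, 0 °C → rt
Reagents that add atoms: p-toluenesulfonyl chloride, Cc1ccc(S(=O)(=O)Cl)cc1
Why: Phenol O-sulfonylation; the aldehyde is untouched, and the sulfonate makes the ring electron-poor for all later chemistry at the benzylic carbon.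

Step 2
Reactants: 2 4-formyl-2-methoxyphenyl 4-methylbenzenesulfonate
Product: 3 rac-2-methoxy-4-(oxiran-2-yl)phenyl 4-methylbenzenesulfonate
Conditions: Me3S+ I−, NaH, DMSO/THF, 0 °C → rt
Reagents that add atoms: trimethylsulfonium iodide, C[S+](C)C.[I-]
Why: Corey–Chaykovsky epoxidation; the sulfonium ylide adds to the electron-poor aldehyde much faster than it attacks the sulfonate, and the betaine closes to the terminal oxirane (racemic).

Step 3
Reactants: 3 rac-2-methoxy-4-(oxiran-2-yl)phenyl 4-methylbenzenesulfonate
Product: 4 2-methoxy-4-[(2S)-oxiran-2-yl]phenyl 4-methylbenzenesulfonate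
Conditions: (S,S)-(salen)Co(OAc) (1 mol %; salen = N,N′-bis(3,5-di-tert-butylsalicylidene)cyclohexane-1,2-diamine dianion), H2O (0.55 equiv), THF, 0 °C → rt
Reagents that add atoms: none
Why: Hydrolytic kinetic resolution of a terminal oxirane; the (S,S) complex of trivalent cobalt is the antipode that hydrates the (R)-oxirane faster, so unreacted (S)-4 should be recovered in high enantiomeric purity (at most half of 3). This sets C1.

Step 4
Reactants: 5 4-(benzyloxy)benzyl chloride; 6 acrolein
Product: 8 rac-1-[4-(benzyloxy)phenyl]but-3-en-2-ol, via 4-(benzyloxy)benzylmagnesium chloride 7 (not isolated)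
Conditions: Mg, 2-MeTHF, 0 °C (slow addition of 5); 6, −78 °C; aq NH4Cl
Reagents that add atoms: none
Why: Grignard formation under slow addition limits Wurtz coupling of the benzylic halide; 1,2-addition to the aldehyde of acrolein at low temperature gives the racemic secondary allylic alcohol.

Step 5
Reactants: 8 rac-1-[4-(benzyloxy)phenyl]but-3-en-2-ol
Product: 9 (1R)-2-[4-(benzyloxy)phenyl]-1-[(2S)-oxiran-2-yl]ethan-1-ol
Conditions: Ti(OiPr)4 (0.2 equiv), D-(−)-diisopropyl tartrate (0.25 equiv), t-BuOOH (0.45 equiv), 4 Å MS, CH2Cl2, −20 °C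
Reagents that add atoms: tert-butyl hydroperoxide, CC(C)(C)OO
Why: Sharpless kinetic resolution; with the D-(−)-tartrate the (R)-alcohol is the fast-reacting enantiomer and is epoxidised on the face that gives the erythro epoxy alcohol, so C5 (S) and C6 (R) are fixed together. The substoichiometric oxidant keeps the product enantiomerically enriched and leaves the slow enantiomer of 8 behind.

Step 6
Reactants: 9 (1R)-2-[4-(benzyloxy)phenyl]-1-[(2S)-oxiran-2-yl]ethan-1-ol
Product: 10 (2S)-2-[(1R)-1-(benzyloxy)-2-[4-(benzyloxy)phenyl]ethyl]oxirane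
Conditions: NaH, BnBr, Bu4NI (cat.), THF, −20 → 0 °C
Reagents that add atoms: benzyl bromide, BrCc1ccccc1
Why: Williamson etherification; at low temperature with iodide catalysis O-benzylation should outrun Payne rearrangement of the epoxy alkoxide, and neither stereocentre is touched.

Step 7
Reactants: 11 1,3-dithiane
Product: 13 2-(tert-butyldimethylsilyl)-1,3-dithiane, via 2-lithio-1,3-dithiane 12 (not isolated)
Conditions: n-BuLi, THF, −30 °C; TBSCl, −78 °C → rt
Reagents that add atoms: tert-butyldimethylsilyl chloride, CC(C)(C)[Si](C)(C)Cl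
Why: Deprotonation of the dithiane C2–H and C-silylation of the resulting anion, the standard preparation of the linchpin.

Step 8
Reactants: 13 2-(tert-butyldimethylsilyl)-1,3-dithiane; 4 2-methoxy-4-[(2S)-oxiran-2-yl]phenyl 4-methylbenzenesulfonate; 10 (2S)-2-[(1R)-1-(benzyloxy)-2-[4-(benzyloxy)phenyl]ethyl]oxirane
Product: 17 4-[(1R)-1-[(tert-butyldimethylsilyl)oxy]-2-{2-[(2S,3R)-3-(benzyloxy)-4-[4-(benzyloxy)phenyl]-2-hydroxybutyl]-1,3-dithian-2-yl}ethyl]-2-methoxyphenyl 4-methylbenzenesulfonate, via lithiated silyl dithiane 14 (not isolated), via lithium alkoxide adduct 15 (not isolated), via Brook-rearranged dithianyllithium 16 (not isolated)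
Conditions: 13 (1.1 equiv), t-BuLi (1.05 equiv), Et2O, −78 → −45 °C; 4, Et2O, −78 → −25 °C; then 10, HMPA, Et2O, −78 → 0 °C; aq NH4Cl
Reagents that add atoms: none
Why: Deprotonation of 13 gives 14, a bulky sulfur- and silicon-stabilised carbanion that opens oxirane 4 by SN2 attack at its CH2 terminus (C2); this forms C2–C3 and leaves C1 untouched as lithium alkoxide 15, and in diethyl ether the tight O–Li pair does not attack silicon. HMPA then solvates lithium, the alkoxide adds to silicon, and the silicate collapses by 1,4-Brook rearrangement to silyl ether 16 with the charge back on the dithiane carbon. 16 opens 10 at its CH2 terminus (C4), forming C3–C4 and releasing the C5 alkoxide, which is protonated on work-up. The closest known reaction type is the one-flask, solvent-controlled three-component coupling of a 2-silyl-1,3-dithiane with two different terminal epoxides (anion relay chemistry). No ring closes and no stereocentre is formed; C1, C5 and C6 are carried over unchanged because no carbinol carbon is attacked. The step needs terminal regioselectivity in both openings, secured by the bulk of 14 and 16, the absence of a Lewis acid and the electron-poor sulfonyloxyarene, which disfavours benzylic opening of 4. It also needs the two epoxides to react in order (HMPA is withheld until 4 is consumed) and the aryl sulfonate to survive (no free t-BuLi, low temperature).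

Step 9
Reactants: 17 silyloxy hydroxy dithiane from step 8
Product: 18 4-[(1R,5S,6R)-6-(benzyloxy)-7-[4-(benzyloxy)phenyl]-1-[(tert-butyldimethylsilyl)oxy]-5-hydroxy-3-oxoheptyl]-2-methoxyphenyl 4-methylbenzenesulfonate
Conditions: Hg(ClO4)2·3H2O, CaCO3, THF/H2O, 0 °C
Reagents that add atoms: water, O
Why: Thiophilic metal-assisted hydrolysis of the dithioketal; the carbonate buffer and low temperature should prevent β-elimination or retro-aldol cleavage of the β-silyloxy β′-hydroxy ketone.

Step 10
Reactants: 18 β-hydroxy ketone from step 9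
Product: 19 4-[(1R,3S,5S,6R)-6-(benzyloxy)-7-[4-(benzyloxy)phenyl]-1-[(tert-butyldimethylsilyl)oxy]-3,5-dihydroxyheptyl]-2-methoxyphenyl 4-methylbenzenesulfonate
Conditions: Me4NBH(OAc)3, MeCN/AcOH (1:1), −30 °C
Reagents that add atoms: none
Why: Evans–Saksena reduction; the C5 hydroxyl exchanges onto boron and delivers hydride intramolecularly through a chair transition state with the C5 substituent equatorial, which gives the 3,5-anti diol and sets C3. The silyl ether on O1 cannot act as a competing director.

Step 11
Reactants: 19 anti diol from step 10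
Product: 20 4-[(1R)-2-{(4S,6S)-6-[(1R)-1-(benzyloxy)-2-[4-(benzyloxy)phenyl]ethyl]-2,2-dimethyl-1,3-dioxan-4-yl}-1-[(tert-butyldimethylsilyl)oxy]ethyl]-2-methoxyphenyl 4-methylbenzenesulfonate
Conditions: 2,2-dimethoxypropane, PPTS (cat.), CH2Cl2, rt
Reagents that add atoms: 2,2-dimethoxypropane, COC(C)(C)OC
Why: Acetonide formation by transacetalisation of the 1,3-diol; O3 and O5 are masked together so that O1 can be addressed alone, and the benzylic silyl ether is stable to the mild anhydrous acid.

Step 12
Reactants: 20 acetonide silyl ether from step 11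
Product: 21 4-[(1R)-2-{(4R,6S)-6-[(1R)-1-(benzyloxy)-2-[4-(benzyloxy)phenyl]ethyl]-2,2-dimethyl-1,3-dioxan-4-yl}-1-hydroxyethyl]-2-methoxyphenyl 4-methylbenzenesulfonate
Conditions: Bu4NF, AcOH (1:1), THF, 0 °C → rt
Reagents that add atoms: none
Why: Fluoride desilylation; the acetic acid buffer keeps the medium from becoming basic enough to attack the aryl sulfonate, and the acetonide is inert.

Step 13
Reactants: 21 benzylic alcohol from step 12
Product: 22 4-[(1R)-2-{(4S,6S)-6-[(1R)-1-(benzyloxy)-2-[4-(benzyloxy)phenyl]ethyl]-2,2-dimethyl-1,3-dioxan-4-yl}-1-[(methylsulfonyl)oxy]ethyl]-2-methoxyphenyl 4-methylbenzenesulfonate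
Conditions: Ms2O, Et3N, CH2Cl2, −20 °C; used crude
Reagents that add atoms: methanesulfonic anhydride, CS(=O)(=O)OS(C)(=O)=O
Why: O-sulfonylation of the secondary benzylic alcohol with retention at C1; the anhydride is used so that no chloride ion is present to displace the benzylic mesylate, and the electron-poor ring makes the mesylate stable enough to handle.

Step 14
Reactants: 22 acetonide mesylate from step 13
Product: 24 4-{(2S,4R,6S)-6-[(1R)-1-(benzyloxy)-2-[4-(benzyloxy)phenyl]ethyl]-4-hydroxyoxan-2-yl}-2-methoxyphenyl 4-methylbenzenesulfonate, via diol mesylate 23 (not isolated)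
Conditions: CSA (cat.), MeOH/CH2Cl2, 0 °C → rt; then iPr2NEt, 40 °C
Reagents that add atoms: none
Why: Acid-catalysed transacetalisation frees the 3,5-diol (the strained anti acetonide should cleave quickly); the C5 hydroxyl then displaces the benzylic mesylate by intramolecular SN2 attack (6-exo-tet) with inversion at C1, which gives the 2,6-trans oxane. The sulfonyloxyarene disfavours ionisation at C1, and four-membered closure by O3 cannot compete.

Step 15
Reactants: 24 trans oxane from step 14
Product: 25 4-{(2S,4R,6S)-4-hydroxy-6-[(1R)-1-hydroxy-2-(4-hydroxyphenyl)ethyl]oxan-2-yl}-2-methoxyphenyl 4-methylbenzenesulfonate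
Conditions: H2 (1 atm), Pd(OH)2/C, EtOAc/MeOH, rt
Reagents that add atoms: none
Why: Hydrogenolysis of the aryl and the secondary alkyl benzyl ethers; the ring C1–O bond is a hindered dialkyl benzylic ether on a still electron-poor arene and should be cleaved much more slowly.

Step 16
Reactants: 25 triol sulfonate from step 15
Product: 26 (2S,4R,6S)-2-(4-hydroxy-3-methoxyphenyl)-6-[(1R)-1-hydroxy-2-(4-hydroxyphenyl)ethyl]oxan-4-ol
Conditions: Mg, MeOH, rt
Reagents that add atoms: none
Why: Reductive S–O cleavage of the aryl sulfonate by electron transfer from magnesium in methanol; room temperature avoids hot hydroxide, which could open the p-hydroxybenzylic ether through a quinone methide and epimerise C1.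

## Compound list

1 | vanillin (4-hydroxy-3-methoxybenzaldehyde) | COc1cc(C=O)ccc1O | starting material
2 | 4-formyl-2-methoxyphenyl 4-methylbenzenesulfonate | COc1cc(C=O)ccc1OS(=O)(=O)c1ccc(C)cc1 | intermediate
3 | rac-2-methoxy-4-(oxiran-2-yl)phenyl 4-methylbenzenesulfonate | COc1cc(C2CO2)ccc1OS(=O)(=O)c1ccc(C)cc1 | intermediate
4 | 2-methoxy-4-[(2S)-oxiran-2-yl]phenyl 4-methylbenzenesulfonate | COc1cc([C@H]2CO2)ccc1OS(=O)(=O)c1ccc(C)cc1 | intermediate
5 | 4-(benzyloxy)benzyl chloride | ClCc1ccc(OCc2ccccc2)cc1 | starting material
6 | acrolein | C=CC=O | starting material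
7 | 4-(benzyloxy)benzylmagnesium chloride | Cl[Mg]Cc1ccc(OCc2ccccc2)cc1 | intermediate
8 | rac-1-[4-(benzyloxy)phenyl]but-3-en-2-ol | C=CC(O)Cc1ccc(OCc2ccccc2)cc1 | intermediate
9 | (1R)-2-[4-(benzyloxy)phenyl]-1-[(2S)-oxiran-2-yl]ethan-1-ol | C1O[C@@H]1[C@H](O)Cc1ccc(OCc2ccccc2)cc1 | intermediate
10 | (2S)-2-[(1R)-1-(benzyloxy)-2-[4-(benzyloxy)phenyl]ethyl]oxirane | C1O[C@@H]1[C@H](OCc1ccccc1)Cc1ccc(OCc2ccccc2)cc1 | intermediate
11 | 1,3-dithiane | C1CSCSC1 | starting material
12 | 2-lithio-1,3-dithiane | [Li]C1SCCCS1 | intermediate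
13 | 2-(tert-butyldimethylsilyl)-1,3-dithiane | CC(C)(C)[Si](C)(C)C1SCCCS1 | intermediate
14 | 2-lithio-2-(tert-butyldimethylsilyl)-1,3-dithiane | CC(C)(C)[Si](C)(C)C1([Li])SCCCS1 | intermediate
15 | lithium (1R)-2-[2-(tert-butyldimethylsilyl)-1,3-dithian-2-yl]-1-[3-methoxy-4-(tosyloxy)phenyl]ethoxide | COc1cc([C@H](O[Li])CC2([Si](C)(C)C(C)(C)C)SCCCS2)ccc1OS(=O)(=O)c1ccc(C)cc1 | intermediate
16 | 2-lithio-2-{(2R)-2-[(tert-butyldimethylsilyl)oxy]-2-[3-methoxy-4-(tosyloxy)phenyl]ethyl}-1,3-dithiane | COc1cc([C@H](O[Si](C)(C)C(C)(C)C)CC2([Li])SCCCS2)ccc1OS(=O)(=O)c1ccc(C)cc1 | intermediate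
17 | 4-[(1R)-1-[(tert-butyldimethylsilyl)oxy]-2-{2-[(2S,3R)-3-(benzyloxy)-4-[4-(benzyloxy)phenyl]-2-hydroxybutyl]-1,3-dithian-2-yl}ethyl]-2-methoxyphenyl 4-methylbenzenesulfonate | COc1cc([C@H](O[Si](C)(C)C(C)(C)C)CC2(C[C@H](O)[C@H](OCc3ccccc3)Cc3ccc(OCc4ccccc4)cc3)SCCCS2)ccc1OS(=O)(=O)c1ccc(C)cc1 | intermediate
18 | 4-[(1R,5S,6R)-6-(benzyloxy)-7-[4-(benzyloxy)phenyl]-1-[(tert-butyldimethylsilyl)oxy]-5-hydroxy-3-oxoheptyl]-2-methoxyphenyl 4-methylbenzenesulfonate | COc1cc([C@H](O[Si](C)(C)C(C)(C)C)CC(=O)C[C@H](O)[C@H](OCc3ccccc3)Cc3ccc(OCc4ccccc4)cc3)ccc1OS(=O)(=O)c1ccc(C)cc1 | intermediate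
19 | 4-[(1R,3S,5S,6R)-6-(benzyloxy)-7-[4-(benzyloxy)phenyl]-1-[(tert-butyldimethylsilyl)oxy]-3,5-dihydroxyheptyl]-2-methoxyphenyl 4-methylbenzenesulfonate (3,5-anti) | COc1cc([C@H](O[Si](C)(C)C(C)(C)C)C[C@@H](O)C[C@H](O)[C@H](OCc3ccccc3)Cc3ccc(OCc4ccccc4)cc3)ccc1OS(=O)(=O)c1ccc(C)cc1 | intermediate
20 | 4-[(1R)-2-{(4S,6S)-6-[(1R)-1-(benzyloxy)-2-[4-(benzyloxy)phenyl]ethyl]-2,2-dimethyl-1,3-dioxan-4-yl}-1-[(tert-butyldimethylsilyl)oxy]ethyl]-2-methoxyphenyl 4-methylbenzenesulfonate | COc1cc([C@H](O[Si](C)(C)C(C)(C)C)C[C@@H]2C[C@@H]([C@H](OCc3ccccc3)Cc3ccc(OCc4ccccc4)cc3)OC(C)(C)O2)ccc1OS(=O)(=O)c1ccc(C)cc1 | intermediate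
21 | 4-[(1R)-2-{(4R,6S)-6-[(1R)-1-(benzyloxy)-2-[4-(benzyloxy)phenyl]ethyl]-2,2-dimethyl-1,3-dioxan-4-yl}-1-hydroxyethyl]-2-methoxyphenyl 4-methylbenzenesulfonate | COc1cc([C@H](O)C[C@@H]2C[C@@H]([C@H](OCc3ccccc3)Cc3ccc(OCc4ccccc4)cc3)OC(C)(C)O2)ccc1OS(=O)(=O)c1ccc(C)cc1 | intermediate
22 | 4-[(1R)-2-{(4S,6S)-6-[(1R)-1-(benzyloxy)-2-[4-(benzyloxy)phenyl]ethyl]-2,2-dimethyl-1,3-dioxan-4-yl}-1-[(methylsulfonyl)oxy]ethyl]-2-methoxyphenyl 4-methylbenzenesulfonate | COc1cc([C@H](OS(C)(=O)=O)C[C@@H]2C[C@@H]([C@H](OCc3ccccc3)Cc3ccc(OCc4ccccc4)cc3)OC(C)(C)O2)ccc1OS(=O)(=O)c1ccc(C)cc1 | intermediate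
23 | 4-[(1R,3S,5S,6R)-6-(benzyloxy)-7-[4-(benzyloxy)phenyl]-3,5-dihydroxy-1-[(methylsulfonyl)oxy]heptyl]-2-methoxyphenyl 4-methylbenzenesulfonate | COc1cc([C@H](OS(C)(=O)=O)C[C@@H](O)C[C@H](O)[C@H](OCc3ccccc3)Cc3ccc(OCc4ccccc4)cc3)ccc1OS(=O)(=O)c1ccc(C)cc1 | intermediate
24 | 4-{(2S,4R,6S)-6-[(1R)-1-(benzyloxy)-2-[4-(benzyloxy)phenyl]ethyl]-4-hydroxyoxan-2-yl}-2-methoxyphenyl 4-methylbenzenesulfonate | COc1cc([C@@H]2C[C@@H](O)C[C@@H]([C@H](OCc3ccccc3)Cc3ccc(OCc4ccccc4)cc3)O2)ccc1OS(=O)(=O)c1ccc(C)cc1 | intermediate
25 | 4-{(2S,4R,6S)-4-hydroxy-6-[(1R)-1-hydroxy-2-(4-hydroxyphenyl)ethyl]oxan-2-yl}-2-methoxyphenyl 4-methylbenzenesulfonate | COc1cc([C@@H]2C[C@@H](O)C[C@@H]([C@H](O)Cc3ccc(O)cc3)O2)ccc1OS(=O)(=O)c1ccc(C)cc1 | intermediate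
26 | (2S,4R,6S)-2-(4-hydroxy-3-methoxyphenyl)-6-[(1R)-1-hydroxy-2-(4-hydroxyphenyl)ethyl]oxan-4-ol | COc1cc([C@@H]2C[C@@H](O)C[C@@H]([C@H](O)Cc3ccc(O)cc3)O2)ccc1O | target

## Step count and least certain steps

Total step count: 16. Longest linear sequence: 12 steps (steps 1, 2, 3, then 8 to 16; the branch from 5 through steps 4, 5, 6 is equally long).

**Step 8 (key step).** The most likely failure is sulfonyl transfer from the aryl tosylate to carbanion 14 or 16 (attack at sulfur), or lateral deprotonation of the tolyl methyl group. Either would consume the anion before it opens an epoxide. Partial benzylic opening of 4 is less likely. The fallback sets out from 1 and returns at 17; it carries the guaiacol oxygen as a silyl ether through the coupling and installs the sulfonate afterwards. Vanillin 1 is silylated (TBSCl, imidazole) to 4-[(tert-butyldimethylsilyl)oxy]-3-methoxybenzaldehyde F1. Corey–Chaykovsky epoxidation gives racemic oxirane F2, and hydrolytic kinetic resolution gives (S)-oxirane F3. The same three-component coupling with 13 and 10 gives bis-silyl hydroxy dithiane F4. The phenolic silyl ether alone is cleaved (KHF2, MeOH) to phenol F5, and phenol-selective tosylation (TsCl, K2CO3, acetone) delivers 17.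

**Step 14.** The most likely failure is solvolysis or ionisation of the benzylic mesylate before the acetonide has gone, with loss of configuration at C1 or capture by methanol, or elimination toward the styrene. The fallback sets out from 19 and returns at 24; it frees the nucleophile with base instead of acid. Diol 19 is acetylated (Ac2O, pyridine, DMAP) to diacetate F6. O1 is desilylated with HF·pyridine to alcohol F7, which is mesylated (Ms2O, Et3N) to diacetate mesylate F8. K2CO3 in MeOH at 0 °C removes both acetates, and the C5 alkoxide closes the ring with inversion to give 24.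

**Step 5.** The most likely failure is slow epoxidation of the monosubstituted alkene, so that the reaction stalls. Titanium-mediated opening of the terminal epoxy alcohol during the long reaction time is also possible, and the enantiomeric purity of 9 is limited by the selectivity factor at the chosen conversion. The fallback sets out from 8 and returns at 9; it separates resolution from epoxidation. Racemate 8 is first resolved with the L-(+)-tartrate to beyond half conversion, which consumes the (S)-alcohol and leaves (2R)-1-[4-(benzyloxy)phenyl]but-3-en-2-ol F9. F9 is then epoxidised with the D-(−)-tartrate (matched pair, full conversion) to 9.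

**Step 15.** The most likely failure is hydrogenolytic cleavage of the benzylic C1–O ring bond while the secondary C6 benzyl ether is still being removed, or catalyst poisoning by sulfur traces from the dithiane stage. The fallback sets out from 24 and returns at 25; it replaces reductive cleavage by Lewis-acid debenzylation (BCl3 with pentamethylbenzene as cation scavenger, CH2Cl2, −78 °C), under which the electron-poor benzylic ring ether should not ionise. It makes no new compound.

## Further compounds

F1 | step 8 | 4-[(tert-butyldimethylsilyl)oxy]-3-methoxybenzaldehyde | COc1cc(C=O)ccc1O[Si](C)(C)C(C)(C)C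
F2 | step 8 | rac-tert-butyl[2-methoxy-4-(oxiran-2-yl)phenoxy]dimethylsilane | COc1cc(C2CO2)ccc1O[Si](C)(C)C(C)(C)C
F3 | step 8 | tert-butyl{2-methoxy-4-[(2S)-oxiran-2-yl]phenoxy}dimethylsilane | COc1cc([C@H]2CO2)ccc1O[Si](C)(C)C(C)(C)C
F4 | step 8 | analogue of 17 with the aryl sulfonate replaced by a tert-butyldimethylsilyl ether | COc1cc([C@H](O[Si](C)(C)C(C)(C)C)CC2(C[C@H](O)[C@H](OCc3ccccc3)Cc3ccc(OCc4ccccc4)cc3)SCCCS2)ccc1O[Si](C)(C)C(C)(C)C
F5 | step 8 | analogue of 17 with a free guaiacol hydroxyl | COc1cc([C@H](O[Si](C)(C)C(C)(C)C)CC2(C[C@H](O)[C@H](OCc3ccccc3)Cc3ccc(OCc4ccccc4)cc3)SCCCS2)ccc1O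
F6 | step 14 | 3,5-di-O-acetate of 19 | COc1cc([C@H](O[Si](C)(C)C(C)(C)C)C[C@@H](OC(C)=O)C[C@H](OC(C)=O)[C@H](OCc3ccccc3)Cc3ccc(OCc4ccccc4)cc3)ccc1OS(=O)(=O)c1ccc(C)cc1
F7 | step 14 | 3,5-di-O-acetate with free C1 hydroxyl | COc1cc([C@H](O)C[C@@H](OC(C)=O)C[C@H](OC(C)=O)[C@H](OCc3ccccc3)Cc3ccc(OCc4ccccc4)cc3)ccc1OS(=O)(=O)c1ccc(C)cc1
F8 | step 14 | 3,5-di-O-acetate C1 mesylate | COc1cc([C@H](OS(C)(=O)=O)C[C@@H](OC(C)=O)C[C@H](OC(C)=O)[C@H](OCc3ccccc3)Cc3ccc(OCc4ccccc4)cc3)ccc1OS(=O)(=O)c1ccc(C)cc1
F9 | step 5 | (2R)-1-[4-(benzyloxy)phenyl]but-3-en-2-ol | C=C[C@H](O)Cc1ccc(OCc2ccccc2)cc1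
F0 | step 15 | none | none
A1 | alternative 1 | 4-(benzyloxy)-3-methoxybenzoate of the C5 hydroxyl of the 3,6-bis(silyloxy)-7-aryl-hept-1-ene segment | COc1cc(C(=O)O[C@@H](C[C@H](O[Si](C)(C)C(C)(C)C)C=C)[C@H](O[Si](C)(C)C(C)(C)C)Cc2ccc(OCc3ccccc3)cc2)ccc1OCc1ccccc1
A2 | alternative 1 | 6-aryl-4-silyloxy-3,4-dihydro-2H-pyran carrying the C6, C7 side chain | COc1cc(C2=C[C@@H](O[Si](C)(C)C(C)(C)C)C[C@@H]([C@H](O[Si](C)(C)C(C)(C)C)Cc3ccc(OCc4ccccc4)cc3)O2)ccc1OCc1ccccc1
A3 | alternative 2 | (3R)-3-[(tert-butyldimethylsilyl)oxy]-3-[3-methoxy-4-(tosyloxy)phenyl]propanal oxime | COc1cc([C@H](O[Si](C)(C)C(C)(C)C)CC=NO)ccc1OS(=O)(=O)c1ccc(C)cc1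
A4 | alternative 2 | (2R)-2-(benzyloxy)-1-[4-(benzyloxy)phenyl]but-3-ene | C=C[C@H](OCc1ccccc1)Cc1ccc(OCc2ccccc2)cc1
A5 | alternative 2 | 3,5-disubstituted 2-isoxazoline with erythro C5/C6 | COc1cc([C@H](O[Si](C)(C)C(C)(C)C)CC2=NO[C@H]([C@H](OCc3ccccc3)Cc3ccc(OCc4ccccc4)cc3)C2)ccc1OS(=O)(=O)c1ccc(C)cc1
A6 | alternative 3 | trans-5,6-epoxy-3-silyloxy-1,7-diarylheptan-1-ol with benzyl-protected phenols | COc1cc([C@@H](O)C[C@@H](O[Si](C)(C)C(C)(C)C)C[C@H]2O[C@@H]2Cc3ccc(OCc4ccccc4)cc3)ccc1OCc1ccccc1
A7 | alternative 3 | 2,6-trans oxane with free C6 hydroxyl, C3 silyl ether and benzyl-protected phenols | COc1cc([C@@H]2C[C@@H](O[Si](C)(C)C(C)(C)C)C[C@@H]([C@H](O)Cc3ccc(OCc4ccccc4)cc3)O2)ccc1OCc1ccccc1
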